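**Retrosynthetic overview**

- Feature: ring B of the drimane half (C5–C10, with the C8 methyl, the C7=C8 bond and an oxygenated C9) is the carbon skeleton of (S)-carvone, and the carvone isopropenyl carbon is C4, the gem-dimethyl carbon bonded to C3 of ring A.
- Late disconnections: the C1=C2/C3=O enone from a C3 carbinol; the aryl ether O–C11 by Mitsunobu reaction with isofraxidin; C9–C11 by a [2,3]-Wittig–Still shift from a C7 allylic ether, which comes from the C9 enone by epoxidation and Wharton transposition.
- Ring A is opened at C3–C4: hydrogen-atom transfer to the isopropenyl group, then 6-exo attack of the tertiary C4 radical on a C3 aldehyde. The aldehyde chain and the C10 methyl come from two α'-alkylations of carvone.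
- Order of rings: ring B is bought as carvone, ring A is closed in step 5, and the two coumarin rings arrive intact with isofraxidin in step 11.

Key step: step 5

Remark: bicyclic compounds carry drimane numbering (ring A = C1–C5 and C10, ring B = C5–C10, C11 on C9, C12 on C8); the C3 carbinol of step 5 is drawn as the equatorial epimer, and either epimer serves because C3 is oxidised in step 13.

**Route**

Step 1
Reactants: 1 (S)-carvone; 2 methyl iodide
Product: 3 (5S)-6-methylcarvone (C6 epimer mixture)
Conditions: LiN(iPr)2 (LDA, commercial solution, 1.05 equiv), THF, −78 °C; MeI, −78 → 0 °C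
Reagents that add atoms: methyl iodide 2, CI
Why: Enolate alkylation: kinetic deprotonation of the enone at C6 (the α'-carbon) gives the cross-conjugated lithium enolate, which is C-methylated; the new C6 centre forms as an epimer mixture of no consequence because step 2 makes it trigonal again.

Step 2
Reactants: 3 (5S)-6-methylcarvone; 4 allyl bromide
Product: 5 (5R,6R)-6-allyl-6-methylcarvone (allyl trans and methyl cis to isopropenyl)
Conditions: LiN(iPr)2 (1.1 equiv), THF, −78 °C; allyl bromide, DMPU, −78 → 0 °C
Reagents that add atoms: allyl bromide 4, C=CCBr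
Why: Enolate alkylation of the tetrasubstituted lithium enolate: allyl bromide should approach the face anti to the neighbouring C5 isopropenyl group, so the quaternary centre (later C10) is set by substrate control with allyl trans and methyl cis to isopropenyl, the arrangement a trans-fused decalin needs.

Step 3
Reactants: 5 (5R,6R)-6-allyl-6-methylcarvone
Product: 7 (5R,6R)-6-(3-hydroxypropyl)-6-methylcarvone, via alkyldisiamylborane 6 (not isolated)
Conditions: disiamylborane (1.2 equiv, made from BH3·THF and 2-methyl-2-butene), THF, −10 → 0 °C; then NaBO3·4H2O, THF/H2O, rt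
Reagents that add atoms: sodium perborate, [Na+].[O-]OB=O (gives the hydroxyl oxygen); disiamylborane, CC(C)C(C)BC(C)C(C)C (its atoms stand in 6 only)
Why: Hydroboration–oxidation: the hindered dialkylborane adds anti-Markovnikov to the monosubstituted allyl alkene much faster than to the 1,1-disubstituted isopropenyl group beside the quaternary carbon or to the conjugated carbonyl (a less hindered borane such as 9-BBN would not make this distinction reliably), and perborate oxidises the C–B bond without the alkaline peroxide that would epoxidise the enone; no stereocentre is formed.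

Step 4
Reactants: 7 (5R,6R)-6-(3-hydroxypropyl)-6-methylcarvone
Product: 8 (5R,6R)-6-methyl-6-(3-oxopropyl)carvone
Conditions: Dess–Martin periodinane (1.2 equiv), CH2Cl2, 0 °C → rt
Reagents that add atoms: none
Why: Dess–Martin oxidation of the primary alcohol stops at the aldehyde under neutral conditions and leaves the enone and the isopropenyl group untouched; no stereocentre is formed.

Step 5
Reactants: 8 (5R,6R)-6-methyl-6-(3-oxopropyl)carvone
Product: 9 3-hydroxy-11-nor-drim-7-en-9-one (trans-fused; 3-OH equatorial and cis to the C10 methyl)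
Conditions: Fe(acac)3 (20 mol%), PhSiH3 (2.5 equiv), degassed EtOH (dilute), 60 °C
Reagents that add atoms: none
Why: Fe(acac)3 and PhSiH3 in ethanol give an iron hydride that transfers a hydrogen atom to the CH2 terminus of the electron-rich isopropenyl group, the tertiary C4 radical adds to the aldehyde carbon C3, and the alkoxy radical is reduced by divalent iron and protonated by ethanol, which returns trivalent iron. The closest known reaction type is the iron-hydride radical cyclization of alkenes onto tethered ketones, of which an aldehyde is the less hindered acceptor of the same class. Ring A closes in the 6-exo-trig mode through a chair-like transition state in which the C4 carbon on C5 and the chain on C10 are both equatorial on ring B, so the trans ring fusion fixed in step 2 is kept and C4 becomes the gem-dimethyl quaternary carbon. The only new stereocentre, C3, is controlled by that chair with the carbonyl oxygen pseudo-equatorial (alcohol cis to the C10 methyl), and its configuration is of no consequence because C3 is oxidised in step 13. The step needs initiation at the isopropenyl group alone and cyclization faster than reduction of the radical or β-scission of the alkoxy radical: the trisubstituted enone alkene is electron-poor and a poor hydrogen-atom acceptor, the enone carbons can be reached by the C4 radical only through a four-membered ring or by attack at the α-carbon, and the diequatorial arrangement holds C3 within bonding distance of C4.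

Step 6
Reactants: 9 3-hydroxy-11-nor-drim-7-en-9-one
Product: 10 3-(tert-butyldimethylsilyloxy)-11-nor-drim-7-en-9-one
Conditions: TBSOTf (1.3 equiv), 2,6-lutidine (2 equiv), CH2Cl2, −78 → 0 °C
Reagents that add atoms: tert-butyldimethylsilyl triflate, CC(C)(C)[Si](C)(C)OS(=O)(=O)C(F)(F)F
Why: Silyl ether formation with the silyl triflate, which is reactive enough for the neopentyl-type secondary C3 alcohol; the ether masks C3–OH against the basic, nucleophilic and organolithium conditions of steps 7 to 11, and no stereocentre changes.

Step 7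
Reactants: 10 3-(tert-butyldimethylsilyloxy)-11-nor-drim-7-en-9-one
Product: 11 7,8-epoxy-3-(tert-butyldimethylsilyloxy)-11-nor-driman-9-one (oxirane oxygen anti to the C10 methyl)
Conditions: 30% aq H2O2 (5 equiv), NaOH (0.3 equiv), MeOH/THF, 0 °C → rt
Reagents that add atoms: hydrogen peroxide, OO
Why: Weitz–Scheffer nucleophilic epoxidation: hydroperoxide adds axially to C7 on the ring B face anti to the axial C10 methyl (the face of H5) and the enolate closes the oxirane at C8 on the same face, since the other face would place the oxygen 1,3-diaxial to that methyl, so C7 and C8 are set by the ring fusion.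

Step 8
Reactants: 11 7,8-epoxy-3-(tert-butyldimethylsilyloxy)-11-nor-driman-9-one
Product: 13 3-(tert-butyldimethylsilyloxy)-11-nor-drim-8-en-7-ol (7-OH pseudoaxial and anti to the C10 methyl), via epoxy hydrazone 12 (not isolated)
Conditions: N2H4·H2O (3 equiv), AcOH (0.3 equiv), MeOH, argon, 0 °C → rt
Reagents that add atoms: hydrazine, NN (its nitrogen atoms stand in 12 only)
Why: Wharton transposition: the epoxy hydrazone opens to an alkenyl diazene that loses N2, which leaves hydrogen at C9, the alkene at C8=C9 and the hydroxyl at C7; the C7–O bond is never broken, so the carbinol keeps the configuration set in step 7.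

Step 9
Reactants: 13 3-(tert-butyldimethylsilyloxy)-11-nor-drim-8-en-7-ol; 14 tributyl(iodomethyl)stannane
Product: 15 7-[(tributylstannyl)methoxy]-3-(tert-butyldimethylsilyloxy)-11-nor-drim-8-ene
Conditions: KH (1.5 equiv), THF, 0 °C; then Bu3SnCH2I, 18-crown-6 (cat.), 0 °C → rt
Reagents that add atoms: tributyl(iodomethyl)stannane 14, CCCC[Sn](CCCC)(CCCC)CI
Why: Williamson etherification of the potassium alkoxide with the reactive α-stannyl primary iodide; the C7 configuration is untouched.

Step 10
Reactants: 15 7-[(tributylstannyl)methoxy]-3-(tert-butyldimethylsilyloxy)-11-nor-drim-8-ene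
Product: 17 3-(tert-butyldimethylsilyloxy)drim-7-en-11-ol (C11 anti to the C10 methyl), via lithiomethyl ether 16 (not isolated)
Conditions: n-BuLi (1.5 equiv), THF, −78 → −40 °C; then H2O
Reagents that add atoms: n-butyllithium, [Li]CCCC (its lithium stands in 16 only)
Why: Still–Wittig [2,3]-sigmatropic rearrangement: tin–lithium exchange gives the α-alkoxy carbanion, which shifts suprafacially through a five-membered envelope transition state, so C11 is delivered to C9 on the face that held the pseudoaxial C7–O bond (anti to the C10 methyl, which sets C9 as the target requires) while C7=C8 is re-formed.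

Step 11
Reactants: 17 3-(tert-butyldimethylsilyloxy)drim-7-en-11-ol; 18 isofraxidin
Product: 19 6,8-dimethoxy-7-{[3-(tert-butyldimethylsilyloxy)drim-7-en-11-yl]oxy}coumarin
Conditions: PPh3 (1.5 equiv), DIAD (1.5 equiv), THF, 0 °C → rt
Reagents that add atoms: isofraxidin 18, COc1cc2ccc(=O)oc2c(OC)c1O
Why: Mitsunobu etherification: the acidic 7-hydroxyl of the coumarin displaces the oxyphosphonium of the primary C11 alcohol by SN2; no stereocentre is involved and C9 carries no acidifying group.

Step 12
Reactants: 19 6,8-dimethoxy-7-{[3-(tert-butyldimethylsilyloxy)drim-7-en-11-yl]oxy}coumarin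
Product: 20 7-[(3-hydroxydrim-7-en-11-yl)oxy]-6,8-dimethoxycoumarin
Conditions: 48% aq HF, MeCN/CH2Cl2, 0 °C → rt
Reagents that add atoms: none
Why: Acidic fluoride desilylation removes the hindered secondary silyl ether while the lactone (which basic fluoride could open), the aryl ether and the trisubstituted alkene are stable; no stereocentre changes.

Step 13
Reactants: 20 7-[(3-hydroxydrim-7-en-11-yl)oxy]-6,8-dimethoxycoumarin
Product: 22 6,8-dimethoxy-7-[(3-oxodrima-1,7-dien-11-yl)oxy]coumarin (CNP0330704.1), via 3-ketone 21 (not isolated)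
Conditions: IBX (4 equiv), DMSO, 25 °C, then 75 °C
Reagents that add atoms: none
Why: IBX oxidation of the secondary alcohol followed in the same flask by IBX dehydrogenation of the ketone through its enol: C4 is quaternary, so only C1–C2 can be desaturated, and none of C5, C9 and C10 is α to the carbonyl, so these centres are kept while the C3 centre is removed.

**Compound list**

1 | (S)-carvone, (5S)-2-methyl-5-(prop-1-en-2-yl)cyclohex-2-en-1-one | CC1=CC[C@@H](CC1=O)C(C)=C | starting material
2 | methyl iodide | CI | starting material
3 | (5S)-6-methylcarvone, C6 epimer mixture | O=C1C(C)=CC[C@H](C(C)=C)C1C | intermediate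
4 | allyl bromide | C=CCBr | starting material
5 | (5R,6R)-6-allyl-6-methylcarvone (allyl trans, methyl cis to isopropenyl) | O=C1C(C)=CC[C@H](C(C)=C)[C@@]1(C)CC=C | intermediate
6 | B-[3-(carvon-6-yl)propyl]disiamylborane from 5 (formed in the flask) | O=C1C(C)=CC[C@H](C(C)=C)[C@@]1(C)CCCB(C(C)C(C)C)C(C)C(C)C | intermediate
7 | (5R,6R)-6-(3-hydroxypropyl)-6-methylcarvone | O=C1C(C)=CC[C@H](C(C)=C)[C@@]1(C)CCCO | intermediate
8 | (5R,6R)-6-methyl-6-(3-oxopropyl)carvone | O=C1C(C)=CC[C@H](C(C)=C)[C@@]1(C)CCC=O | intermediate
9 | 3-hydroxy-11-nor-drim-7-en-9-one; trans-decalin, H5 anti to the C10 methyl, 3-OH equatorial and cis to the C10 methyl | O=C1C(C)=CC[C@@H]2C(C)(C)[C@H](O)CC[C@]21C | intermediate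
10 | 3-(tert-butyldimethylsilyloxy)-11-nor-drim-7-en-9-one | O=C1C(C)=CC[C@@H]2C(C)(C)[C@H](O[Si](C)(C)C(C)(C)C)CC[C@]21C | intermediate
11 | 7,8-epoxy-3-(tert-butyldimethylsilyloxy)-11-nor-driman-9-one; oxirane oxygen anti to the C10 methyl, cis to H5 | O=C1[C@@]2(C)O[C@H]2C[C@@H]3C(C)(C)[C@H](O[Si](C)(C)C(C)(C)C)CC[C@]31C | intermediate
12 | C9 hydrazone of 11 (formed in the flask) | NN=C1[C@@]2(C)O[C@H]2C[C@@H]3C(C)(C)[C@H](O[Si](C)(C)C(C)(C)C)CC[C@]31C | intermediate
13 | 3-(tert-butyldimethylsilyloxy)-11-nor-drim-8-en-7-ol; 7-OH pseudoaxial, anti to the C10 methyl | O[C@H]1C[C@@H]2C(C)(C)[C@H](O[Si](C)(C)C(C)(C)C)CC[C@@]2(C)C=C1C | intermediate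
14 | tributyl(iodomethyl)stannane | CCCC[Sn](CCCC)(CCCC)CI | starting material
15 | 7-[(tributylstannyl)methoxy]-3-(tert-butyldimethylsilyloxy)-11-nor-drim-8-ene | CCCC[Sn](CCCC)(CCCC)CO[C@H]1C[C@@H]2C(C)(C)[C@H](O[Si](C)(C)C(C)(C)C)CC[C@@]2(C)C=C1C | intermediate
16 | 7-(lithiomethoxy)-3-(tert-butyldimethylsilyloxy)-11-nor-drim-8-ene (formed in the flask) | [Li]CO[C@H]1C[C@@H]2C(C)(C)[C@H](O[Si](C)(C)C(C)(C)C)CC[C@@]2(C)C=C1C | intermediate
17 | 3-(tert-butyldimethylsilyloxy)drim-7-en-11-ol; C11 anti to the C10 methyl (H9 cis to it) | OC[C@H]1C(C)=CC[C@@H]2C(C)(C)[C@H](O[Si](C)(C)C(C)(C)C)CC[C@]21C | intermediate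
18 | isofraxidin, 7-hydroxy-6,8-dimethoxy-2H-chromen-2-one | COc1cc2ccc(=O)oc2c(OC)c1O | starting material
19 | 6,8-dimethoxy-7-{[3-(tert-butyldimethylsilyloxy)drim-7-en-11-yl]oxy}coumarin (configuration as in 17) | COc1cc2ccc(=O)oc2c(OC)c1OC[C@H]1C(C)=CC[C@@H]2C(C)(C)[C@H](O[Si](C)(C)C(C)(C)C)CC[C@]21C | intermediate
20 | 7-[(3-hydroxydrim-7-en-11-yl)oxy]-6,8-dimethoxycoumarin | COc1cc2ccc(=O)oc2c(OC)c1OC[C@H]1C(C)=CC[C@@H]2C(C)(C)[C@H](O)CC[C@]21C | intermediate
21 | 6,8-dimethoxy-7-[(3-oxodrim-7-en-11-yl)oxy]coumarin (formed in the flask) | COc1cc2ccc(=O)oc2c(OC)c1OC[C@H]1C(C)=CC[C@@H]2C(C)(C)C(=O)CC[C@]21C | intermediate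
22 | 7-{[(1S,4aS,8aR)-2,5,5,8a-tetramethyl-6-oxo-1,4,4a,5,6,8a-hexahydronaphthalen-1-yl]methoxy}-6,8-dimethoxy-2H-chromen-2-one (CNP0330704.1) | COc1cc2ccc(=O)oc2c(OC)c1OC[C@H]1C(C)=CC[C@@H]2C(C)(C)C(=O)C=C[C@]21C | target

**Step count and risks**

Total: 13 steps. Longest linear sequence: 13 steps, from (S)-carvone 1 to 22.

Steps most likely to fail:

1. Step 5 (radical closure of ring A). The tertiary radical may be reduced before it cyclizes (net hydrogenation of the isopropenyl group), the alkoxy radical may revert by β-scission, or the aldehyde may be consumed by the silane in ethanol. Fallback: it sets out from 8. Markovnikov addition of HBr (33% in AcOH, 0 °C) to the isopropenyl group should give the tertiary bromide of 8 F1. Slow addition of Bu3SnH with AIBN in benzene at 80 °C then produces the same C4 radical by bromine abstraction, free of the iron hydride and of ethanol, and closes ring A by the known tin-hydride 6-exo cyclization of alkyl radicals onto aldehydes. The fallback comes back to the route at 9.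

2. Step 8 (Wharton transposition). Hydrazone formation at C9, which stands between the quaternary C10 and the fully substituted oxirane carbon C8, may be too slow, so that hydrazine attacks the oxirane or the material degrades. Fallback: it sets out from 11. NaBH4 in MeOH at 0 °C should reduce the ketone to the epoxy alcohol F2 (either C9 epimer serves). NaH, CS2 and then MeI in THF convert it into the S-methyl xanthate F3. Bu3SnH with AIBN in toluene at 100 °C forms the C9 radical, which opens the oxirane at C8–O, and the C7 alkoxy radical takes hydrogen from the stannane (radical deoxygenation of the Barton–McCombie type with epoxide fragmentation). The C7–O bond is again untouched, and the fallback comes back to the route at 13.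

3. Step 10 (Still–Wittig shift). Because the terminus C9 lies next to the quaternary C10, the carbanion may undergo the [1,2]-shift or be protonated without forming the C9–C11 bond. Fallback: it sets out from 13. MnO2 in CH2Cl2 oxidises the allylic alcohol to the transposed enone 3-(tert-butyldimethylsilyloxy)-11-nor-drim-8-en-7-one F4. Copper-catalysed conjugate addition of (iPrO)Me2SiCH2MgCl (CuBr·SMe2, THF, −78 → −30 °C) should occur axially at C9, anti to the C10 methyl, and trapping of the enolate in the flask with PhNTf2 gives the C7 enol triflate F5. Pd(OAc)2, PPh3, Bu3N and HCO2H in DMF at 60 °C reduce the triflate to the C7=C8 alkene, the 11-silyl drimene F6. Tamao oxidation (KF, KHCO3, 30% H2O2, THF/MeOH) turns the C11–Si bond into C11–OH, and the fallback comes back to the route at 17.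

**Further compounds**

F1 | step 5 | hydrobromide of 8, 5-(2-bromopropan-2-yl)-6-methyl-6-(3-oxopropyl)-2-methylcyclohex-2-en-1-one (configuration of 8) | O=C1C(C)=CC[C@H](C(C)(C)Br)[C@@]1(C)CCC=O
F2 | step 8 | 7,8-epoxy-3-(tert-butyldimethylsilyloxy)-11-nor-driman-9-ol (C9 epimer mixture) | OC1[C@@]2(C)O[C@H]2C[C@@H]3C(C)(C)[C@H](O[Si](C)(C)C(C)(C)C)CC[C@]31C
F3 | step 8 | O-[7,8-epoxy-3-(tert-butyldimethylsilyloxy)-11-nor-driman-9-yl] S-methyl xanthate | CSC(=S)OC1[C@@]2(C)O[C@H]2C[C@@H]3C(C)(C)[C@H](O[Si](C)(C)C(C)(C)C)CC[C@]31C
F4 | step 10 | 3-(tert-butyldimethylsilyloxy)-11-nor-drim-8-en-7-one | O=C1C[C@@H]2C(C)(C)[C@H](O[Si](C)(C)C(C)(C)C)CC[C@@]2(C)C=C1C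
F5 | step 10 | 11-(isopropoxydimethylsilyl)-3-(tert-butyldimethylsilyloxy)drim-7-en-7-yl triflate (C11 anti to the C10 methyl) | CC(C)O[Si](C)(C)C[C@H]1C(C)=C(OS(=O)(=O)C(F)(F)F)C[C@@H]2C(C)(C)[C@H](O[Si](C)(C)C(C)(C)C)CC[C@]21C
F6 | step 10 | 11-(isopropoxydimethylsilyl)-3-(tert-butyldimethylsilyloxy)drim-7-ene | CC(C)O[Si](C)(C)C[C@H]1C(C)=CC[C@@H]2C(C)(C)[C@H](O[Si](C)(C)C(C)(C)C)CC[C@]21C
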